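Start from the end. The flasks, the readings and the questions are these.

| flask | X | E | L | remark | time |
|---|---|---|---|---|---|
| south-east | 0.25 M | 0.37 M | 14 mM | run made earlier |  |
| south-west | 0.55 M | 0.37 M | 14 mM | run made earlier |  |
| north | 0.37 M | 0.37 M | 7 mM | run made earlier |  |
| flask | 0.37 M | 0.370 M | 14 mM |  | 8.0 min |

| run | time / min | X / % | Q / % |
|---|---|---|---|
| south-east | 0.667 | 0 | 41.2 |
| south-east | 2.00 | 0.2 | 41.3 |
| south-east | 4.00 | 0 | 41.2 |
| south-east | 6.00 | 0 | 41.5 |
| south-east | 8.00 | 0 | 41.3 |
| south-west | 0.667 | 3.6 | 43.7 |
| south-west | 1.33 | 0.5 | 44.5 |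
| south-west | 2.50 | 0.3 | 44.8 |
| south-west | 4.00 | 0 | 45.4 |
| south-west | 8.00 | 0 | 45.2 |
| north | 0.667 | 2.9 | 31.8 |
| north | 1.33 | 0.3 | 32.7 |
| north | 2.50 | 0 | 32.6 |
| north | 4.00 | 0 | 32.7 |
| north | 8.00 | 0 | 32.7 |

(standard deviation of a reading: 0.3 percentage points)

- steps thought possible: E + X -> D; 2 Z -> G; X + Z -> Q + Z; X + J -> Z + Q; L -> 2 J
- the reaction counts as stopped when no species that holds the X changes by six tenths of a point or more over the second half of the time

- the state of affairs at 8.0 min: stopped, and by what, or still going (forward and back rates have come level / all of X has reacted / it is still moving)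
- part of the X gone at 8.0 min
- the Q standing at 8.0 min, as a percentage of the X charged

At 4.00 min X reads 0%, 0% and 0% in the south-east, south-west and north runs, and Q then stays flat within the scatter. So two chemists expect the same of the flask by 8.0 min, and what they dispute is the Q standing then.

The first holds a count: L starts the chains, so Q per L charged should be fixed. She reads 17.3 in the north run and 17.8 in the south-west run, and with 14 mM of L that gives Q at 65.4% of the X charged.

The second holds a split: X goes either to D with E or to Q through the radicals, so dQ/dD = r/[E], where r is the concentration of E at which the two routes take X equally. Integrated, this is Q = r ln(E_start/E_end), with E_end = E_start − (X_start − Q) once X is gone. From the last readings he gets r = 0.204 M in the south-east run and 0.148 M in the south-west run, both at the flask's L. The north run, with half that L, gives 0.108 M, so r has to be read at the right L. Interpolated to the flask's X charge, r is 0.182 M: the split constant of the flask, the Q made per unit of ln(E_start/E_end), a selectivity factor with the unit of a concentration.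

In this flask E_start equals X_start, so E_end = Q and Q = r ln(E_start/Q). Starting from the mean share of the south-east and south-west runs, taken on the flask's X as 0.160 M, one Newton step gives 0.156 M, which is 42.3% of the X charged.

He grants her count its ground: it holds in the two runs she read, with X to L at 52.9 and 39.3. The south-east run, at 17.9, gives 7.37 Q per L, and the flask, at 26.4, stands lower in X to L than both of her runs.

The forecast sides with him: all of X has reacted, 100% of X gone and Q at 42.3%, within 40.8% to 44%, stopped “through complete use of X, not through an equilibrium”.

    E + X → D (k = 0.340 /M/s)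
    2 Z → G (k = 1.70 × 10⁸ /M/s)
    X + Z → Q + Z, rate k3*[Z]*[X] (k = 27000 /M/s)
    X + J → Z + Q (k = 1.30 × 10⁶ /M/s)
    L → 2 J (k = 0.0680 /s)

At 8.0 min in the flask, all of X has reacted: 100% of X gone and Q at 42.1%, below the count's 65.4%. Of their charges, X stands at 0% and E at 42%, less of X than of E. Reckoned back from that Q, r of the flask is 0.180 M, beside the carried 0.182 M. In the neighbouring flask, with 0.056 M of L in place of 14 mM, Q stands at 62.4% at 8.0 min, and the same reckoning gives r = 0.490 M, more than the flask's.

(The numbers in the tables come from a simulation from invented constants; the scatter is artificial.)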